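## Retrosynthetic overview

1. The sulfate, the free catechol and the formyl group of the arene are set last: C3′ lithiation–formylation, ether cleavage, catechol silylene, O-sulfation, fluoride release.
2. The strategy rests on ring A. Its gem-dimethyl carbon C4 is bonded to C5 and its C1 to the ring-fusion carbon C10, which are the α- and β-carbons of a ring B cyclohexenone (C6 ketone, C5=C10). A 1,1-dimethylbutadiene unit therefore supplies C1–C4 in one (4+2) step that forms C1–C10 and C4–C5 and closes ring A.
3. The parent 4-methylpenta-1,3-diene (poor s-cis population, oligomerises under acid) is replaced by its 2-silyloxy derivative. The extra C2 oxygen is removed by Wolff–Kishner reduction, and the C6 ketone becomes the C5=C6 alkene through the axial alcohol and anti elimination.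
4. The ring B enone comes from (R)-pulegone via (R)-5-methylcyclohexenone and its 3-phenylsulfanyl enone. Two α′-alkylations anti to the C8 methyl (arylmethyl first, methyl second) set C9, and reduction–hydrolysis transposes the enone.
5. Order of ring formation: ring B (chiral pool), then attachment of the arene, then ring A (key step).

Key step: step 11

Numbering: decalin carbons C1–C10 as in the target (ring A = C1–C5 and C10, ring B = C5–C10); aryl carbons C1′ (bearing the CH2) to C6′.

Assumption: the target is taken as drawn, as the free aryl hydrogen sulfate, and is released in that form in the last step, although it would keep better as a salt.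

## Route

Step 1
Reactants: 1 (R)-pulegone
Product: 2 pulegone oxide, (6R)-2,2,6-trimethyl-1-oxaspiro[2.5]octan-4-one (both epoxide diastereomers)
Conditions: 30% H2O2, LiOH (cat.), MeOH, 0 °C to rt
Reagents that add atoms: hydrogen peroxide OO
Why: Nucleophilic (Weitz–Scheffer) epoxidation of the electron-poor exocyclic enone double bond, which leaves the methyl-bearing stereocentre (future C8) untouched; the epoxide configuration is of no consequence.

Step 2
Reactants: 2 pulegone oxide
Product: 3 (5R)-5-methyl-2-(phenylsulfanyl)cyclohexan-1-one (C2 epimers)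
Conditions: PhSNa, THF, reflux; aqueous work-up
Reagents that add atoms: sodium benzenethiolate [Na+].[S-]c1ccccc1
Why: The thiolate opens the epoxide at the carbon α to the ketone and the β-alkoxide so formed loses acetone by retro-aldol cleavage, a known degradation of this epoxide to the 2-sulfanyl ketone.

Step 3
Reactants: 3 (5R)-5-methyl-2-(phenylsulfanyl)cyclohexan-1-one
Product: 5 (R)-5-methylcyclohex-2-en-1-one, via sulfoxide 4 (not isolated)
Conditions: mCPBA, CH2Cl2, −78 °C; then CaCO3, toluene, 90 °C
Reagents that add atoms: none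
Why: Sulfide oxidation and thermal syn elimination of the β-keto sulfoxide (sulfoxide pyrolysis) can place the double bond only between C2 and C3, so the 5-methyl enone forms regiospecifically without touching the stereocentre.

Step 4
Reactants: 5 (R)-5-methylcyclohex-2-en-1-one
Product: 7 (S)-5-methyl-3-(phenylsulfanyl)cyclohex-2-en-1-one, via sulfanyl ketone 6 (not isolated)
Conditions: PhSH, Et3N (cat.), CH2Cl2, 0 °C to rt; then NCS, 0 °C; then Et3N, rt
Reagents that add atoms: benzenethiol Sc1ccccc1
Why: Thia-Michael addition followed by Pummerer-type α-chlorination of the sulfide and loss of HCl returns the conjugated double bond with sulfur on the β-carbon (oxidative β-sulfenylation of an enone), giving a vinylogous thioester whose carbonyl position is fixed so that the stereocentre cannot be lost by symmetrisation.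

Step 5
Reactants: 8 2,4,5-trimethoxybenzaldehyde
Product: 9 (2,4,5-trimethoxyphenyl)methanol
Conditions: NaBH4, MeOH, 0 °C
Reagents that add atoms: none
Why: Borohydride reduction of an aromatic aldehyde.

Step 6
Reactants: 9 (2,4,5-trimethoxyphenyl)methanol
Product: 10 1-(bromomethyl)-2,4,5-trimethoxybenzene (used at once)
Conditions: PBr3, Et2O, 0 °C
Reagents that add atoms: phosphorus tribromide BrP(Br)Br
Why: Bromide displaces the activated phosphite of a benzylic alcohol; the electron-rich bromide is not stored, to avoid self-condensation.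

Step 7
Reactants: 7 (S)-5-methyl-3-(phenylsulfanyl)cyclohex-2-en-1-one; 10 1-(bromomethyl)-2,4,5-trimethoxybenzene
Product: 11 (5R,6S)-5-methyl-3-(phenylsulfanyl)-6-(2,4,5-trimethoxybenzyl)cyclohex-2-en-1-one (arylmethyl trans to the 5-methyl)
Conditions: LiN(iPr)2 (LDA), THF, −78 °C; then 10, −78 to −30 °C
Reagents that add atoms: none
Why: Kinetic α′-deprotonation of the vinylogous thioester gives the cross-conjugated enolate (Stork–Danheiser alkylation), which should be benzylated at C6 mainly anti to the neighbouring methyl group; this centre is made planar again in step 8.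

Step 8
Reactants: 11 (5R,6S)-5-methyl-3-(phenylsulfanyl)-6-(2,4,5-trimethoxybenzyl)cyclohex-2-en-1-one
Product: 12 (5R,6R)-5,6-dimethyl-3-(phenylsulfanyl)-6-(2,4,5-trimethoxybenzyl)cyclohex-2-en-1-one
Conditions: LiN(iPr)2 (LDA), THF, −78 °C; MeI, DMPU, −78 to −20 °C
Reagents that add atoms: iodomethane CI
Why: A second kinetic α′-enolisation and methylation; iodomethane should approach the enolate carbon anti to the adjacent pseudoaxial methyl group, so the new methyl ends trans and the arylmethyl group cis to it, which sets the quaternary centre (future C9).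

Step 9
Reactants: 12 (5R,6R)-5,6-dimethyl-3-(phenylsulfanyl)-6-(2,4,5-trimethoxybenzyl)cyclohex-2-en-1-one
Product: 14 (4R,5R)-4,5-dimethyl-4-(2,4,5-trimethoxybenzyl)cyclohex-2-en-1-one, via allylic alcohol 13 (not isolated)
Conditions: LiAlH4, Et2O, 0 °C; then 2 M HCl, THF, rt
Reagents that add atoms: water O
Why: 1,2-Reduction and acid hydrolysis of the γ-hydroxy vinyl sulfide with allylic transposition (Stork–Danheiser enone transposition) move the carbonyl to the former sulfur-bearing carbon and leave the quaternary carbon in the γ-position; no stereocentre is involved.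

Step 10
Reactants: 15 mesityl oxide (4-methylpent-3-en-2-one)
Product: 16 tert-butyl(dimethyl)[(4-methylpenta-1,3-dien-2-yl)oxy]silane
Conditions: LiN(iPr)2 (LDA), THF, −78 °C; TBSCl, DMPU, −78 °C to rt
Reagents that add atoms: tert-butyldimethylsilyl chloride CC(C)(C)[Si](C)(C)Cl
Why: Kinetic deprotonation of the acetyl methyl group and O-silylation of the cross-conjugated lithium dienolate give the 2-silyloxydiene.

Step 11
Reactants: 14 (4R,5R)-4,5-dimethyl-4-(2,4,5-trimethoxybenzyl)cyclohex-2-en-1-one; 16 tert-butyl(dimethyl)[(4-methylpenta-1,3-dien-2-yl)oxy]silane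
Product: 17 2-(tert-butyldimethylsilyloxy)-4,4,8,9-tetramethyl-9-(2,4,5-trimethoxybenzyl)-cis-decal-2-en-6-one (H5, H10, 8-CH3 and the 9-arylmethyl group on one face; 9-CH3 on the other)
Conditions: 16 (2.5 equiv), HN(SO2CF3)2 (10 mol %), CH2Cl2, −78 to −40 °C; Et3N quench
Reagents that add atoms: none
Why: The silyl triflimide formed in the flask from HN(SO2CF3)2 and 16 activates the enone carbonyl, and the electron-rich 2-silyloxydiene adds suprafacially across C5=C10 in a strongly asynchronous (4+2) cycloaddition in which C1–C10 forms ahead of C4–C5 (in the limit a Mukaiyama–Michael addition followed by ring closure). The closest known reaction type is the acid-catalysed Diels–Alder reaction of hindered 4,4-disubstituted 2-silyloxy-1,3-dienes with cyclohex-2-enones, which gives cis-octalones with a quaternary carbon next to the ring fusion. Ring A is closed by this intermolecular (4+2) annulation as a six-membered carbocycle (the second bond corresponds to a 6-endo-trig attack of C5 on C4). C10 is set by approach of the diene anti to the pseudoaxial C9 arylmethyl group and the C8 methyl group, which lie on the same face of the half-chair enone, and C5 follows from the cis addition and is erased in step 14. The step needs C1-to-C10 and C4-to-C5 regiochemistry and anti facial selectivity; the first is secured because the silyloxy group makes C1 the nucleophilic terminus and C10 is the electrophilic β-carbon, the second by the two substituents on one face of 14. The silyloxy group is there because the parent 4-methylpenta-1,3-diene populates the s-cis form poorly and oligomerises under acid, whereas the silyl dienol ether has a raised HOMO and can also react stepwise.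

Step 12
Reactants: 17 cis-decalenone silyl enol ether
Product: 19 6-hydroxy-4,4,8,9-tetramethyl-9-(2,4,5-trimethoxybenzyl)-cis-decalin-2-one (6-OH axial on ring B and anti to H5), via silyl enol ether alcohol 18 (not isolated)
Conditions: LiBH(s-Bu)3 (L-Selectride), THF, −78 to 0 °C; then 1 M HCl, THF, rt
Reagents that add atoms: none
Why: The bulky hydride should attack the C6 ketone from the equatorial direction because the axial face is blocked by the axial C1 methylene of the cis-decalin, giving the axial alcohol anti to H5 before C5 can epimerise, and mild acid then hydrolyses the silyl enol ether to the C2 ketone.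

Step 13
Reactants: 19 6-hydroxy-cis-decalin-2-one
Product: 20 4,4,8,9-tetramethyl-9-(2,4,5-trimethoxybenzyl)-cis-decalin-6-ol (6-OH axial, anti to H5)
Conditions: N2H4·H2O, KOH, diethylene glycol, 130 then 200 °C
Reagents that add atoms: none
Why: Wolff–Kishner reduction (Huang–Minlon procedure) of the unhindered C2 ketone; with C6 already an alcohol the strongly basic medium cannot open ring A by retro-Michael cleavage.

Step 14
Reactants: 20 cis-decalin-6-ol
Product: 21 1-{[(1R,2R,8aS)-1,2,5,5-tetramethyl-1,2,3,5,6,7,8,8a-octahydronaphthalen-1-yl]methyl}-2,4,5-trimethoxybenzene (C5=C6 alkene)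
Conditions: POCl3, pyridine, 0 to 60 °C
Reagents that add atoms: none
Why: Anti E2 elimination of the axial dichlorophosphate, in which the antiperiplanar axial H5 should be lost to give the more substituted C5=C6 alkene (Zaitsev orientation), erasing the C5 centre.

Step 15
Reactants: 21 trimethoxyaryl alkene
Product: 22 2,3,6-trimethoxy-5-{[(1R,2R,8aS)-1,2,5,5-tetramethyl-1,2,3,5,6,7,8,8a-octahydronaphthalen-1-yl]methyl}benzaldehyde (formyl at C3′)
Conditions: n-BuLi, TMEDA, THF, 0 °C; DMF, −78 °C to rt; aq NH4Cl
Reagents that add atoms: N,N-dimethylformamide CN(C)C=O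
Why: Directed ortho-lithiation at C3′, the position flanked by the 2′- and 4′-methoxy groups, followed by formylation with DMF.

Step 16
Reactants: 22 trimethoxy aldehyde
Product: 23 2,3,6-trihydroxy-5-{[(1R,2R,8aS)-1,2,5,5-tetramethyl-1,2,3,5,6,7,8,8a-octahydronaphthalen-1-yl]methyl}benzaldehyde (handled under argon)
Conditions: BBr3, CH2Cl2, −78 to −20 °C; aq NaHCO3 quench at −78 °C
Reagents that add atoms: none
Why: Lewis-acid cleavage of the three aryl methyl ethers, chelation-assisted for the two that flank the formyl group; low temperature and a basic quench are meant to keep the trisubstituted alkene from being protonated.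

Step 17
Reactants: 23 trihydroxy aldehyde
Product: 24 4′,5′-O-(di-tert-butylsilanediyl) derivative of 23 (2′-OH free)
Conditions: tBu2Si(OTf)2, 2,6-lutidine, CH2Cl2, 0 °C
Reagents that add atoms: di-tert-butylsilyl bis(trifluoromethanesulfonate) CC(C)(C)[Si](OS(=O)(=O)C(F)(F)F)(OS(=O)(=O)C(F)(F)F)C(C)(C)C
Why: Only the 4′,5′-catechol pair can form the five-membered cyclic silylene, which leaves the hindered, hydrogen-bonded 2′-OH free.

Step 18
Reactants: 24 catechol silylene
Product: 25 2′-O-sulfate of 24 (aryl hydrogen sulfate, carried on as the crude pyridinium salt)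
Conditions: SO3·pyridine (excess), pyridine, 50 °C
Reagents that add atoms: sulfur trioxide–pyridine complex O=S(=O)=O.c1ccncc1
Why: O-Sulfation of the one remaining phenol with the SO3·pyridine complex.

Step 19
Reactants: 25 silylene-protected aryl sulfate
Product: 26 2-formyl-3,4-dihydroxy-6-{[(1R,2R,8aS)-1,2,5,5-tetramethyl-1,2,3,5,6,7,8,8a-octahydronaphthalen-1-yl]methyl}phenyl hydrogen sulfate (target)
Conditions: HF·pyridine, pyridine, THF, 0 °C; then sulfonic acid resin (H+ form), MeOH/H2O, 0 °C
Reagents that add atoms: none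
Why: Fluoride cleaves the two Si–O bonds of the silylene without touching the aryl sulfate, and cation exchange gives the free hydrogen sulfate.

## Compound list

1 | (R)-pulegone | C[C@@H]1CCC(=C(C)C)C(=O)C1 | starting material
2 | pulegone oxide, (6R)-2,2,6-trimethyl-1-oxaspiro[2.5]octan-4-one | C[C@@H]1CCC2(OC2(C)C)C(=O)C1 | intermediate
3 | (5R)-5-methyl-2-(phenylsulfanyl)cyclohexan-1-one | C[C@@H]1CCC(Sc2ccccc2)C(=O)C1 | intermediate
4 | (5R)-5-methyl-2-(phenylsulfinyl)cyclohexan-1-one | C[C@@H]1CCC(S(=O)c2ccccc2)C(=O)C1 | intermediate (not isolated)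
5 | (R)-5-methylcyclohex-2-en-1-one | C[C@@H]1CC=CC(=O)C1 | intermediate
6 | (5S)-5-methyl-3-(phenylsulfanyl)cyclohexan-1-one (C3 epimers) | C[C@@H]1CC(Sc2ccccc2)CC(=O)C1 | intermediate (not isolated)
7 | (S)-5-methyl-3-(phenylsulfanyl)cyclohex-2-en-1-one | C[C@@H]1CC(Sc2ccccc2)=CC(=O)C1 | intermediate
8 | 2,4,5-trimethoxybenzaldehyde | COc1cc(OC)c(C=O)cc1OC | starting material
9 | (2,4,5-trimethoxyphenyl)methanol | COc1cc(OC)c(CO)cc1OC | intermediate
10 | 1-(bromomethyl)-2,4,5-trimethoxybenzene | COc1cc(OC)c(CBr)cc1OC | intermediate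
11 | (5R,6S)-5-methyl-3-(phenylsulfanyl)-6-(2,4,5-trimethoxybenzyl)cyclohex-2-en-1-one | C[C@@H]1CC(Sc2ccccc2)=CC(=O)[C@H]1Cc1cc(OC)c(OC)cc1OC | intermediate
12 | (5R,6R)-5,6-dimethyl-3-(phenylsulfanyl)-6-(2,4,5-trimethoxybenzyl)cyclohex-2-en-1-one | C[C@@H]1CC(Sc2ccccc2)=CC(=O)[C@]1(C)Cc1cc(OC)c(OC)cc1OC | intermediate
13 | (5R,6R)-5,6-dimethyl-3-(phenylsulfanyl)-6-(2,4,5-trimethoxybenzyl)cyclohex-2-en-1-ol (C1 epimers) | C[C@@H]1CC(Sc2ccccc2)=CC(O)[C@]1(C)Cc1cc(OC)c(OC)cc1OC | intermediate (not isolated)
14 | (4R,5R)-4,5-dimethyl-4-(2,4,5-trimethoxybenzyl)cyclohex-2-en-1-one | C[C@@H]1CC(=O)C=C[C@]1(C)Cc1cc(OC)c(OC)cc1OC | intermediate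
15 | mesityl oxide (4-methylpent-3-en-2-one) | CC(=O)C=C(C)C | starting material
16 | tert-butyl(dimethyl)[(4-methylpenta-1,3-dien-2-yl)oxy]silane | C=C(O[Si](C)(C)C(C)(C)C)C=C(C)C | intermediate
17 | 2-(tert-butyldimethylsilyloxy)-4,4,8,9-tetramethyl-9-(2,4,5-trimethoxybenzyl)-cis-decal-2-en-6-one | C[C@@H]1CC(=O)[C@@H]2[C@@H](CC(O[Si](C)(C)C(C)(C)C)=CC2(C)C)[C@]1(C)Cc1cc(OC)c(OC)cc1OC | intermediate
18 | 2-(tert-butyldimethylsilyloxy)-4,4,8,9-tetramethyl-9-(2,4,5-trimethoxybenzyl)-cis-decal-2-en-6-ol (6-OH axial) | C[C@@H]1C[C@@H](O)[C@@H]2[C@@H](CC(O[Si](C)(C)C(C)(C)C)=CC2(C)C)[C@]1(C)Cc1cc(OC)c(OC)cc1OC | intermediate (not isolated)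
19 | 6-hydroxy-4,4,8,9-tetramethyl-9-(2,4,5-trimethoxybenzyl)-cis-decalin-2-one (6-OH axial) | C[C@@H]1C[C@@H](O)[C@@H]2[C@@H](CC(=O)CC2(C)C)[C@]1(C)Cc1cc(OC)c(OC)cc1OC | intermediate
20 | 4,4,8,9-tetramethyl-9-(2,4,5-trimethoxybenzyl)-cis-decalin-6-ol (6-OH axial) | C[C@@H]1C[C@@H](O)[C@@H]2[C@@H](CCCC2(C)C)[C@]1(C)Cc1cc(OC)c(OC)cc1OC | intermediate
21 | 1-{[(1R,2R,8aS)-1,2,5,5-tetramethyl-1,2,3,5,6,7,8,8a-octahydronaphthalen-1-yl]methyl}-2,4,5-trimethoxybenzene | C[C@@H]1CC=C2[C@@H](CCCC2(C)C)[C@]1(C)Cc1cc(OC)c(OC)cc1OC | intermediate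
22 | 2,3,6-trimethoxy-5-{[(1R,2R,8aS)-1,2,5,5-tetramethyl-1,2,3,5,6,7,8,8a-octahydronaphthalen-1-yl]methyl}benzaldehyde | C[C@@H]1CC=C2[C@@H](CCCC2(C)C)[C@]1(C)Cc1cc(OC)c(OC)c(C=O)c1OC | intermediate
23 | 2,3,6-trihydroxy-5-{[(1R,2R,8aS)-1,2,5,5-tetramethyl-1,2,3,5,6,7,8,8a-octahydronaphthalen-1-yl]methyl}benzaldehyde | C[C@@H]1CC=C2[C@@H](CCCC2(C)C)[C@]1(C)Cc1cc(O)c(O)c(C=O)c1O | intermediate
24 | 4′,5′-O-(di-tert-butylsilanediyl) derivative of 23 | C[C@@H]1CC=C2[C@@H](CCCC2(C)C)[C@]1(C)Cc3cc4O[Si](C(C)(C)C)(C(C)(C)C)Oc4c(C=O)c3O | intermediate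
25 | 2′-O-sulfate (hydrogen sulfate) of 24 | C[C@@H]1CC=C2[C@@H](CCCC2(C)C)[C@]1(C)Cc3cc4O[Si](C(C)(C)C)(C(C)(C)C)Oc4c(C=O)c3OS(=O)(=O)O | intermediate
26 | 2-formyl-3,4-dihydroxy-6-{[(1R,2R,8aS)-1,2,5,5-tetramethyl-1,2,3,5,6,7,8,8a-octahydronaphthalen-1-yl]methyl}phenyl hydrogen sulfate | C[C@@H]1CC=C2[C@@H](CCCC2(C)C)[C@]1(C)Cc1cc(O)c(O)c(C=O)c1OS(=O)(=O)O | target

## Step count and risks

Total step count: 19. Longest linear sequence: 16 steps (steps 1–4, 7–9 and 11–19, from (R)-pulegone).

Steps most likely to fail: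

1. Step 11 (ring A annulation). The second C–C bond (C4–C5, a quaternary carbon beside a tertiary one) may fail to close so that the reaction stops at the open-chain Michael stage. The diene may also be protodesilylated faster than it adds, or the electron-rich arene may attack the activated enone. The fallback sets out from enone 14 and comes back at alkene 21, bypassing steps 11–14. The Grignard reagent from 2-(3-chloropropyl)-2-methyl-1,3-dioxolane is added to 14 (CuBr·SMe2 cat., Me3SiCl, THF, −78 °C), anti to the arylmethyl group, to give the keto ketal F1. Aqueous HCl in THF frees the diketone F2. KOH in methanol then effects intramolecular aldol condensation of this 1,7-diketone to the ring-A-annulated enone F3 (C4=C5, 4-methyl, C6 ketone). Me2CuLi adds the second methyl group to C4 and the C5 enolate so formed is trapped with PhNTf2 as the enol triflate F4. Pd(OAc)2, PPh3, HCO2H and Bu3N in DMF then reduce the triflate to 21. This detour places the C5=C6 bond regiospecifically.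

2. Step 14 (dehydration). Elimination may run toward C7 instead of C5, chloride may substitute at C6, or a cationic pathway may bring about methyl migration from C4. The fallback sets out from alcohol 20 and comes back at 21. Oxidation with Dess–Martin periodinane gives the ketone F5. Triflation under equilibrating conditions (Tf2O, 2,6-di-tert-butyl-4-methylpyridine, CH2Cl2) toward the more substituted side gives the enol triflate F4. Palladium–formate reduction as above then gives 21.

3. Step 16 (ether cleavage). Protonation of the C5=C6 alkene may be followed by capture of the resulting cation by the liberated 2′-phenol (ether ring closure), or cleavage of the 5′-methoxy group may remain incomplete. The fallback sets out from 22 and comes back at 23. MgI2·OEt2 in toluene removes only the two methyl groups ortho to the aldehyde and gives the dihydroxy methoxy aldehyde F6. PhI(OAc)2 in aqueous acetonitrile oxidises the para-methoxyphenol unit to the hydroxyquinone F7 with loss of methanol. Na2S2O4 in THF/water reduces F7 to 23.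

## Further compounds

F1 | step 11 | (3R,4R,5R)-4,5-dimethyl-3-[3-(2-methyl-1,3-dioxolan-2-yl)propyl]-4-(2,4,5-trimethoxybenzyl)cyclohexan-1-one (side chain anti to the arylmethyl group) | C[C@@H]1CC(=O)C[C@@H](CCCC2(C)OCCO2)[C@]1(C)Cc1cc(OC)c(OC)cc1OC
F2 | step 11 | 4,5-dimethyl-3-(4-oxopentyl)-4-(2,4,5-trimethoxybenzyl)cyclohexan-1-one (same configuration as F1) | C[C@@H]1CC(=O)C[C@@H](CCCC(C)=O)[C@]1(C)Cc1cc(OC)c(OC)cc1OC
F3 | step 11 | 4,8,9-trimethyl-9-(2,4,5-trimethoxybenzyl)decal-4-en-6-one (C4=C5 enone, H10 cis to the arylmethyl group) | C[C@@H]1CC(=O)C2=C(C)CCC[C@H]2[C@]1(C)Cc1cc(OC)c(OC)cc1OC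
F4 | step 11 | 4,4,8,9-tetramethyl-9-(2,4,5-trimethoxybenzyl)decal-5-en-6-yl trifluoromethanesulfonate | C[C@@H]1CC(OS(=O)(=O)C(F)(F)F)=C2[C@@H](CCCC2(C)C)[C@]1(C)Cc1cc(OC)c(OC)cc1OC
F5 | step 14 | 4,4,8,9-tetramethyl-9-(2,4,5-trimethoxybenzyl)-cis-decalin-6-one | C[C@@H]1CC(=O)[C@@H]2[C@@H](CCCC2(C)C)[C@]1(C)Cc1cc(OC)c(OC)cc1OC
F6 | step 16 | 2,6-dihydroxy-3-methoxy-5-{[(1R,2R,8aS)-1,2,5,5-tetramethyl-1,2,3,5,6,7,8,8a-octahydronaphthalen-1-yl]methyl}benzaldehyde | C[C@@H]1CC=C2[C@@H](CCCC2(C)C)[C@]1(C)Cc1cc(OC)c(O)c(C=O)c1O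
F7 | step 16 | 2-hydroxy-3,6-dioxo-5-{[(1R,2R,8aS)-1,2,5,5-tetramethyl-1,2,3,5,6,7,8,8a-octahydronaphthalen-1-yl]methyl}cyclohexa-1,4-diene-1-carbaldehyde | C[C@@H]1CC=C2[C@@H](CCCC2(C)C)[C@]1(C)CC3=CC(=O)C(O)=C(C=O)C3=O
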